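**Retrosynthetic overview**
1. Target 17 is opened to the acyclic (9S)-9-hydroxy-3,5,7-triketo tert-butyl ester 13. Ring C and ring A are both unzipped at once, and only ring B is bought.
2. Forward ring order, in one flask: ring C first (the C9-OH condenses on the C5 ketone and the stereogenic C–O bond is never broken). Ring A follows (tert-butyl β-keto ester → acylketene → C4a–C5 bond → aromatisation), then desilylation.
3. 13 comes from a crossed Claisen (flavanone C8–C8a bond) of side-chain acetoacetate 5 with (S)-δ-hydroxy-β-keto ester 12. The side chain on the α-carbon of 5 can only end up at C6.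
4. 12 comes from a Ti/BINOL vinylogous Mukaiyama aldol of O-silyl vanillin 7 with Chan's diene 10. This sets the only stereocentre.
5. 5 comes from Tsuji–Trost alkylation of tert-butyl acetoacetate 4 with 3, and 3 comes from a Schenck ene reaction of geranyl acetate 1.

Assumption: (S)-BINOL is taken to send Chan's diene to the Si face of 7, as it does with benzaldehyde; the antipodal ligand is used if a Mosher check says otherwise.
Assumption: metal salts (enolates, alkoxides) of a numbered compound carry the number of that compound.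

**Step 1**
Reactants: 1 geranyl acetate
Product: 3 (2E,5E)-7-hydroxy-3,7-dimethylocta-2,5-dien-1-yl acetate, via allylic hydroperoxide 2 (not isolated)
Conditions: O2, tetraphenylporphyrin (0.2 mol%), white LED, CH2Cl2, 0 °C; then PPh3 (1.05 equiv), 0 °C → rt; chromatography removes the 6-hydroxy-7-ene regioisomer (about 1:1)
Reagents that add atoms: dioxygen, O=O
Why: In this Schenck ene reaction singlet oxygen attacks only the electron-rich C6=C7 olefin (C2=C3 is deactivated by the allylic acetate), abstraction of a C5–H gives the tertiary hydroperoxide with a new E C5=C6 bond, and PPh3 reduces the O–O bond without touching the olefins.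

**Step 2**
Reactants: 3 (2E,5E)-7-hydroxy-3,7-dimethylocta-2,5-dien-1-yl acetate; 4 tert-butyl acetoacetate
Product: 5 tert-butyl (4E,7E)-2-acetyl-9-hydroxy-5,9-dimethyldeca-4,7-dienoate (C2 epimers)
Conditions: 4 (1.5 equiv), NaH (1.4 equiv), THF, 0 °C; then 3, Pd(PPh3)4 (3 mol%), rt → 45 °C
Reagents that add atoms: none
Why: In this Tsuji–Trost allylic alkylation zerovalent palladium ionises only the primary allylic acetate (the free tertiary allylic alcohol is inert), and the soft bulky enolate attacks the CH2 terminus of the syn π-allyl complex faster than syn/anti exchange, so the linear 2E product forms; the new α-centre is epimerisable and vanishes in ring A.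

**Step 3**
Reactants: 6 vanillin
Product: 7 4-(tert-butyldimethylsilyloxy)-3-methoxybenzaldehyde
Conditions: TBSCl (1.1 equiv), imidazole (1.1 equiv), CH2Cl2, rt
Reagents that add atoms: tert-butyldimethylsilyl chloride, CC(C)(C)[Si](C)(C)Cl
Why: Standard phenol silylation masks the acidic OH for the Lewis-acid and polyanion steps and tempers ionisation of the later benzylic C–O bond.

**Step 4**
Reactants: 8 methyl acetoacetate
Product: 10 1-methoxy-1,3-bis(trimethylsilyloxy)buta-1,3-diene (Chan's diene), via mono(silyl enol ether) 9 (not isolated)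
Conditions: Me3SiOTf (2.2 equiv), Et3N (2.4 equiv), Et2O, 0 °C → rt; decant from the salt phase, bulb-to-bulb distillation
Reagents that add atoms: trimethylsilyl triflate, C[Si](C)(C)OS(=O)(=O)C(F)(F)F
Why: Under soft enolisation (Simchen conditions) O-silylation of the enol is followed by silylation of the ester carbonyl, and Et3N then removes the vinylogous γ-proton to give the bis(silyloxy)diene.

**Step 5**
Reactants: 7 4-(tert-butyldimethylsilyloxy)-3-methoxybenzaldehyde; 10 Chan's diene
Product: 12 methyl (5S)-5-[4-(tert-butyldimethylsilyloxy)-3-methoxyphenyl]-5-hydroxy-3-oxopentanoate, via bis-silylated aldol adduct 11 (not isolated)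
Conditions: Ti(OiPr)4/(S)-BINOL (1:1, 10 mol%), 4 Å MS, THF, 10 (1.6 equiv), −78 °C → rt; then 1 M aq HCl, THF, 0 °C, 10 min
Reagents that add atoms: none
Why: In this catalytic asymmetric vinylogous Mukaiyama aldol addition the (S)-BINOL–titanium complex binds the aldehyde and shields its Re face, so the terminal carbon of 10 adds to the Si face and sets (S)-C5 (the future C2), and brief acid removes only the two Me3Si groups.

**Step 6**
Reactants: 5 tert-butyl (4E,7E)-2-acetyl-9-hydroxy-5,9-dimethyldeca-4,7-dienoate; 12 methyl (5S)-5-aryl-5-hydroxy-3-oxopentanoate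
Product: 13 tert-butyl (9S)-9-[4-(tert-butyldimethylsilyloxy)-3-methoxyphenyl]-9-hydroxy-2-[(2E,5E)-7-hydroxy-3,7-dimethylocta-2,5-dien-1-yl]-3,5,7-trioxononanoate (tautomer and C2-epimer mixture, used crude)
Conditions: 5 (1.3 equiv), LiN(iPr)2 (3.05 equiv per 5), THF, −78 → 0 °C; separately 12, LiN(iPr)2 (2.05 equiv), THF, −78 °C; combine, −78 → 0 °C, 3 h; AcOH/THF, −78 °C; pH 5 buffer, extraction
Reagents that add atoms: none
Why: In this crossed Claisen condensation of the Huckin–Weiler/Harris type (a polyanion acylated by the salt of a β-keto ester) threefold deprotonation of 5 leaves its terminal carbon as the only hard carbanion, double deprotonation of 12 blocks its acidic sites and retro-aldol so only the methyl ester is electrophilic, the tert-butyl ester is too hindered to react, and the carbinol centre is a spectator.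

**Step 7**
Reactants: 13 tert-butyl (9S)-9-aryl-9-hydroxy-2-alkenyl-3,5,7-trioxononanoate
Product: 17 tomentodiplacone B, via dihydropyranone 14 (not isolated), via acylketene 15 (not isolated), via O-silyl flavanone 16 (not isolated)
Conditions: poly(4-vinylpyridinium p-toluenesulfonate) (0.2 equiv), 4 Å MS, toluene, 40 °C, 2 h; cannula-filter and add over 2 h into refluxing toluene (final 3 mM, 110 °C, slow distillation of t-BuOH/toluene), 2 h more; distil down to 0.05 M, 0 °C, AcOH (1.5 equiv), Bu4NF (1.2 equiv, THF), 20 min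
Reagents that add atoms: none
Why: Proposed new method: the C9-OH forms the six-membered hemiketal at the C5 ketone and mild acid dehydrates it to the 2-aryl-2,3-dihydropyran-4-one (known cyclodehydration of δ-hydroxy-1,3-diketones), which ties up the only oxygen that could otherwise give a 2-pyrone; the tert-butyl β-keto ester then loses t-BuOH on neutral heating to an acylketene (Witzeman-type generation) whose only reachable nucleophile is the enol-ether α-carbon C4a, so C-acylation, or 6π closure of the enolised dienylketene as in the last event of a Danheiser benzannulation and as in the biomimetic Claisen cyclisation of 3,5,7-triketo esters, gives the phloroglucinol ring with the side chain locked between 5-OH and 7-OH; the C2–O bond set in step 5 is never broken, the base-free medium avoids retro-oxa-Michael racemisation, and buffered fluoride finally cleaves the aryl silyl ether.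

**Compound list**
1 | geranyl acetate | CC(=O)OC/C=C(\C)CCC=C(C)C | starting material
2 | (2E,5E)-7-hydroperoxy-3,7-dimethylocta-2,5-dien-1-yl acetate | CC(=O)OC/C=C(\C)C/C=C/C(C)(C)OO | intermediate
3 | (2E,5E)-7-hydroxy-3,7-dimethylocta-2,5-dien-1-yl acetate | CC(=O)OC/C=C(\C)C/C=C/C(C)(C)O | intermediate
4 | tert-butyl acetoacetate | CC(=O)CC(=O)OC(C)(C)C | starting material
5 | tert-butyl (4E,7E)-2-acetyl-9-hydroxy-5,9-dimethyldeca-4,7-dienoate | CC(=O)C(C/C=C(\C)C/C=C/C(C)(C)O)C(=O)OC(C)(C)C | intermediate
6 | vanillin | COc1cc(C=O)ccc1O | starting material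
7 | 4-(tert-butyldimethylsilyloxy)-3-methoxybenzaldehyde | COc1cc(C=O)ccc1O[Si](C)(C)C(C)(C)C | intermediate
8 | methyl acetoacetate | CC(=O)CC(=O)OC | starting material
9 | methyl 3-(trimethylsilyloxy)but-2-enoate | COC(=O)C=C(C)O[Si](C)(C)C | intermediate
10 | 1-methoxy-1,3-bis(trimethylsilyloxy)buta-1,3-diene (Chan's diene) | COC(=CC(=C)O[Si](C)(C)C)O[Si](C)(C)C | intermediate
11 | methyl (5S)-5-[4-(tert-butyldimethylsilyloxy)-3-methoxyphenyl]-3,5-bis(trimethylsilyloxy)pent-2-enoate | COC(=O)C=C(O[Si](C)(C)C)C[C@H](O[Si](C)(C)C)c1ccc(O[Si](C)(C)C(C)(C)C)c(OC)c1 | intermediate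
12 | methyl (5S)-5-[4-(tert-butyldimethylsilyloxy)-3-methoxyphenyl]-5-hydroxy-3-oxopentanoate | COC(=O)CC(=O)C[C@H](O)c1ccc(O[Si](C)(C)C(C)(C)C)c(OC)c1 | intermediate
13 | tert-butyl (9S)-9-[4-(tert-butyldimethylsilyloxy)-3-methoxyphenyl]-9-hydroxy-2-[(2E,5E)-7-hydroxy-3,7-dimethylocta-2,5-dien-1-yl]-3,5,7-trioxononanoate | CC(C)(C)OC(=O)C(C/C=C(\C)C/C=C/C(C)(C)O)C(=O)CC(=O)CC(=O)C[C@H](O)c1ccc(O[Si](C)(C)C(C)(C)C)c(OC)c1 | intermediate
14 | tert-butyl 4-{(2S)-2-[4-(tert-butyldimethylsilyloxy)-3-methoxyphenyl]-4-oxo-3,4-dihydro-2H-pyran-6-yl}-2-[(2E,5E)-7-hydroxy-3,7-dimethylocta-2,5-dien-1-yl]-3-oxobutanoate | CC(C)(C)OC(=O)C(C/C=C(\C)C/C=C/C(C)(C)O)C(=O)CC1=CC(=O)C[C@H](O1)c2ccc(O[Si](C)(C)C(C)(C)C)c(OC)c2 | intermediate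
15 | acylketene: 14 with the CH(R)–CO2tBu unit turned into C(R)=C=O | O=C=C(C/C=C(\C)C/C=C/C(C)(C)O)C(=O)CC1=CC(=O)C[C@H](O1)c2ccc(O[Si](C)(C)C(C)(C)C)c(OC)c2 | intermediate
16 | (2S)-4'-O-(tert-butyldimethylsilyl)tomentodiplacone B | COc1cc([C@@H]2CC(=O)c3c(cc(O)c(C/C=C(\C)C/C=C/C(C)(C)O)c3O)O2)ccc1O[Si](C)(C)C(C)(C)C | intermediate
17 | tomentodiplacone B, (2S)-5,7-dihydroxy-2-(4-hydroxy-3-methoxyphenyl)-6-[(2E,5E)-7-hydroxy-3,7-dimethylocta-2,5-dien-1-yl]chroman-4-one | COc1cc([C@@H]2CC(=O)c3c(cc(O)c(C/C=C(\C)C/C=C/C(C)(C)O)c3O)O2)ccc1O | target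

**Total step count:** 7. **Longest linear sequence:** 4 (steps 3-5-6-7; equally 4-5-6-7 and 1-2-6-7).

**Three steps most likely to fail**

Most at risk is step 7. Loss of t-BuOH from the α-substituted β-keto ester may need more heat than the tertiary allylic alcohol and C2 tolerate, or the acylketene may be lost to oligomers. The fallback replaces thermal ketene generation by thiophilic activation at room temperature.
- It sets out from 3, which is coupled as in step 2 with purchased S-tert-butyl acetothioacetate to give S-tert-butyl (4E,7E)-2-acetyl-9-hydroxy-5,9-dimethyldeca-4,7-dienethioate F1.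
- The trilithium salt of F1 is acylated by 12 as in step 6 to the thioester tetraketide F2.
- The pyridinium resin closes ring C to the dihydropyranone thioester F3.
- In the same flask AgOCOCF3 (1.2 equiv) and Na2HPO4 in CH2Cl2 at 20 °C pull off the thiolate, so that C4a is acylated and ring A aromatises.
- The fallback comes back to the route at 16, which is desilylated as before.

Second is step 6. The enolate salt of 12 is a sluggish acylating agent, and its lithium aldolate may undergo retro-aldol before it reacts. The fallback takes the charge off the electrophile.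
- It sets out from 12, which with Et3SiOTf/2,6-lutidine (CH2Cl2, −78 → 0 °C) gives the neutral masked β-keto ester methyl (5S)-5-aryl-3,5-bis(triethylsilyloxy)pent-2-enoate F4.
- Trilithiated 5 adds to its ester at −78 → −20 °C to give the bis(triethylsilyl) enol-ether tetraketide F5.
- Pyridinium p-toluenesulfonate in MeOH at 0 °C strips both Et3Si groups while the aryl silyl ether stays.
- The fallback comes back to the route at 13.

Third is step 2. The π-allyl complex may give branched product, E/Z scrambling or elimination to a triene through the doubly allylic CH2. The fallback replaces π-allyl chemistry by direct SN2 displacement.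
- It sets out from 3, which K2CO3/MeOH converts into (2E,5E)-3,7-dimethylocta-2,5-diene-1,7-diol F6.
- MsCl, LiCl and s-collidine in DMF at 0 °C act only on the primary allylic OH, through the primary mesylate F7, to give (3E,6E)-8-chloro-2,6-dimethylocta-3,6-dien-2-ol F8.
- The sodium enolate of 4 (THF/DMF, NaI catalyst, rt) displaces chloride with the olefin geometry and position retained.
- The fallback comes back to the route at 5.

**Further compounds**
F1 | step 7 | S-tert-butyl (4E,7E)-2-acetyl-9-hydroxy-5,9-dimethyldeca-4,7-dienethioate | CC(=O)C(C/C=C(\C)C/C=C/C(C)(C)O)C(=O)SC(C)(C)C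
F2 | step 7 | S-tert-butyl (9S)-9-[4-(tert-butyldimethylsilyloxy)-3-methoxyphenyl]-9-hydroxy-2-[(2E,5E)-7-hydroxy-3,7-dimethylocta-2,5-dien-1-yl]-3,5,7-trioxononanethioate | CC(C)(C)SC(=O)C(C/C=C(\C)C/C=C/C(C)(C)O)C(=O)CC(=O)CC(=O)C[C@H](O)c1ccc(O[Si](C)(C)C(C)(C)C)c(OC)c1
F3 | step 7 | S-tert-butyl 4-{(2S)-2-[4-(tert-butyldimethylsilyloxy)-3-methoxyphenyl]-4-oxo-3,4-dihydro-2H-pyran-6-yl}-2-[(2E,5E)-7-hydroxy-3,7-dimethylocta-2,5-dien-1-yl]-3-oxobutanethioate | CC(C)(C)SC(=O)C(C/C=C(\C)C/C=C/C(C)(C)O)C(=O)CC1=CC(=O)C[C@H](O1)c2ccc(O[Si](C)(C)C(C)(C)C)c(OC)c2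
F4 | step 6 | methyl (5S)-5-[4-(tert-butyldimethylsilyloxy)-3-methoxyphenyl]-3,5-bis(triethylsilyloxy)pent-2-enoate | COC(=O)C=C(C[C@H](O[Si](CC)(CC)CC)c1ccc(O[Si](C)(C)C(C)(C)C)c(OC)c1)O[Si](CC)(CC)CC
F5 | step 6 | tert-butyl (9S)-9-[4-(tert-butyldimethylsilyloxy)-3-methoxyphenyl]-2-[(2E,5E)-7-hydroxy-3,7-dimethylocta-2,5-dien-1-yl]-3,5-dioxo-7,9-bis(triethylsilyloxy)non-6-enoate | CC(C)(C)OC(=O)C(C/C=C(\C)C/C=C/C(C)(C)O)C(=O)CC(=O)C=C(C[C@H](O[Si](CC)(CC)CC)c1ccc(O[Si](C)(C)C(C)(C)C)c(OC)c1)O[Si](CC)(CC)CC
F6 | step 2 | (2E,5E)-3,7-dimethylocta-2,5-diene-1,7-diol | OC/C=C(\C)C/C=C/C(C)(C)O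
F7 | step 2 | (2E,5E)-7-hydroxy-3,7-dimethylocta-2,5-dien-1-yl methanesulfonate | CS(=O)(=O)OC/C=C(\C)C/C=C/C(C)(C)O
F8 | step 2 | (3E,6E)-8-chloro-2,6-dimethylocta-3,6-dien-2-ol | ClC/C=C(\C)C/C=C/C(C)(C)O
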